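Remark on the chemistry: the SMILES is read as a diaryl ether between C4' of a 3,5,3'-trihydroxy-7-methoxyflavone unit (half 1) and C4' of a 3,5,7-trihydroxy-3'-methoxyflavone unit (half 2). The compound has no stereocentre. Chromone numbering (O1, C2–C4, C4a, C5–C8, C8a, primed locants for ring B) is used for both halves.

## The problem

- Target 24 is two flavonol units on one hinge: the oxygen on C4' of ring B of half 1 is bonded to C4' of ring B of half 2, so six rings hang on a single C–O–C link.
- There is no stereocentre and no stereogenic double bond, so the whole difficulty is constitutional.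
- The halves are near twins. The two pyranone rings therefore cannot come from one reaction run twice on a symmetric intermediate; each ring C needs its own handle on the diaryl ether.
- Nine phenolic or enolic oxygens must be sorted into two methyl ethers (O7 of half 1, O3' of half 2), six free hydroxyls and the bridging ether.
- The bridge joins two electron-rich rings, each with an oxygen ortho to it. It is best made early, while one ring still carries an acceptor, not by coupling two finished flavonols.
- The free polyphenol, above all its two 3-hydroxy-4-pyranone enols, is oxidised easily in base and air, and the methyl ethers rule out a Lewis-acid global deprotection. The last step must be neutral and reductive, so every temporary group is benzyl.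
- The enabling feature is ring A of half 2. Once O7 is capped it has a mirror plane through C7 and C4a; C4 is a lone carbonyl carbon between C4a and C3; and C3 and C2 are the two carbons an arylacetylene on ring B supplies. Ring C can thus be assembled from a C4a–I bond, carbon monoxide and an alkyne, and either hydroxyl ortho to the iodide closes to the same chromone.

## Retrosynthesis

**24 from 23.** Five O–CH2Ph bonds are cut (O3, O5, O3' of half 1; O5, O7 of half 2). A single hydrogenolysis is preferred over mixed protection because it is neutral, spares both methyl ethers and the diaryl ether, and exposes the air-sensitive hexaphenol only at the end. The forward reaction only has to leave the pyranone double bonds untouched.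

**23 from 20 and 19.** The C3–O bond of half 2 is cut, then the O5–benzyl bond. Oxygenating C3 by deprotonation and borate oxidation is chosen over epoxidation of the C2–C3 double bond, because only half 2 has a C3–H, whereas an electrophilic oxidant would also meet the electron-rich 3-benzyloxy enol ether of half 1. Benzylating the chelated 5-hydroxyl of 19 first removes the only acidic proton, so 20 needs one equivalent of base.

**19 from 16, 13 and carbon monoxide (the key cut).** Three bonds of ring C of half 2 are cut: C4a–C4, C4–C3 and O1–C2.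
- Against a chalcone or diketone route this cut needs no second aldehyde or acid on the diaryl ether, which could not be told apart from the one used for half 1. The alkyne of 13 descends from an aryl bromide that is inert through all earlier steps.
- The precursors are much simpler: iodoresorcinol 16 is two steps from phloroglucinol 14, and 13 holds all of half 1.
- The forward reaction must insert CO before alkyne transfer, close 6-endo and not 5-exo, and tolerate two free ortho hydroxyls. The mirror plane of 16 removes any question of which hydroxyl closes.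
- Ring A of half 1 is equally symmetric, so the roles could be reversed. This assignment is chosen because the commercial arenes 1 and 3 carry the ring-B patterns of half 1 and half 2 respectively.

**13 from 11, and 11 from 10 and 8.** The C(sp2)–C(sp) bond is cut back to bromide 11 (Sonogashira ethynylation). Ring C of half 1 is then cut at O1–C2 and C3–O, back to 2'-hydroxychalcone 8. The oxidative chalcone cyclisation closes the pyranone and installs the C3 oxygen in one step, so half 1 needs no late C–H oxidation. It is asked to close through the six-membered mode despite the 6'-benzyloxy group.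

**8 from 4 and 7.** The Cα=Cβ bond is cut (aldol condensation). Aldehyde 4 has no α-hydrogen and ketone 7 is a methyl ketone, so only one cross-product is possible.

**4 from 2 and 3, and 2 from 1.** The bridging C4'–O bond of half 1 is cut. SNAr is preferred over a copper-mediated ether synthesis because the formyl group needed for the chalcone sits para to fluoride and activates it, and the bromide of 3 survives as the latent alkyne. Both partners are commercial benzenes; the hydroxyl of 1 is benzylated first so that it cannot compete as nucleophile.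

**7 from 6 and 5.** Two O–C bonds are cut. The para hydroxyl of 5 is the only one not chelated to the acetyl group and takes the methyl; one of the two equivalent chelated hydroxyls then takes the benzyl.

**16 from 15 and 14.** The C–I bond and one O–benzyl bond are cut. The iodide is asked to enter between the two hydroxyls of 15, the position that resorcinols iodinate under bicarbonate buffering.

## Roads not taken

**Alternative 1:** ring B of half 2 would be built by cycloaddition.
- Cut: ring bonds C3'–C4' and C5'–C6' of half 2.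
- Key step: inverse-demand Diels–Alder reaction of pyrone A1 with aryl ethynyl ether A2, then decarboxylative aromatisation to benzoate A3 with the diaryl ether in place.
- Merits: the bridge forms without any activating group, and polarity matching fixes the regiochemistry (nucleophilic alkyne terminus to the pyrone carbon next to the ring oxygen).
- Weak points: aryl ethynyl ethers are laborious and thermally fragile, and the 3-methoxy group makes A1 a poorer diene, so heat is needed. The ring created is a vanillate-type benzene that can be bought fully substituted. After A3 both pyranone rings and all oxygen sorting remain.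
- Comparison: this road would be better if neither ring could carry an acceptor. Here the chosen plan sets against it that the formyl group of 2 is needed anyway and gives bridge 4 in one step from two commercial arenes.

**Alternative 2:** ring A of half 2 would be built by a biomimetic Claisen cyclisation.
- Cut: the C4a–C5 bond of half 2.
- Key step: triketoester A4 is folded by a magnesium alkoxide so that chain carbon C6 attacks the ester carbon, giving 2',4',6'-trihydroxychalcone A5.
- Merits: acyclic-to-aromatic logic, no transition metal or pressure vessel, and a symmetric ring A that poses no regiochemical question in the later O1–C2 closure. In these respects it equals or betters the chosen plan.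
- Weak points: A4 needs a polyanion assembly of a cinnamoyl tetracarbonyl chain. Such chains are enol mixtures in which lactonisation to a hydroxypyranone and aldol closure to a resorcylate compete with the Claisen mode, and the enone invites internal Michael addition. A5 would still have to be protected and oxidatively cyclised with a free 6'-hydroxyl.
- Comparison: the ring it builds is available as 14 or 5. The chosen plan sets against it a bought ring A and three ring-C bonds formed in one predictable operation.

**Alternative 3:** ring C of half 1 would be closed by aryne annulation.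
- Cut: O1–C8a and C4–C4a.
- Key step: the aryne released by fluoride from silyl triflate A6 is attacked by the enolate oxygen of α-benzyloxy ketoester A7, and the aryl anion closes on the ester to give flavone A8.
- Merits: two bonds in one step, aryne regiochemistry steered correctly by the flanking methoxy group, and the C3 oxygen already in place at ring closure. On this last point it is better than the chosen plan, which spends steps 12 and 13 on the C3 oxygen of half 2.
- Weak points: ketoester enolates normally attack arynes through carbon, so the required O-attack is the minor mode. A6 and A7 each take several steps. The 5,7-dimethoxy pattern of A8 fits only half 1 after a chelation-controlled 5-demethylation, which would have to spare two other methyl ethers and the benzyl groups.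
- Comparison: the chosen plan sets against it four commercial arenes, the reliable chemoselectivity of the palladium sequence, and a protecting-group set that falls in one hydrogenolysis.

Key step: step 11

## Route

Abbreviation used in names: Ar* = 4-[2-(benzyloxy)-4-(3,5-bis(benzyloxy)-7-methoxy-4-oxo-4H-chromen-2-yl)phenoxy]-3-methoxyphenyl (ring B of half 2 carrying benzyl-protected half 1).

Step 1
Reactants: 1 4-fluoro-3-hydroxybenzaldehyde
Product: 2 3-(benzyloxy)-4-fluorobenzaldehyde
Conditions: BnBr, K2CO3, DMF, rt
Reagents that add atoms: benzyl bromide, BrCc1ccccc1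
Why: Williamson ether synthesis; capping the phenol keeps its phenoxide from deactivating the fluoroarene or acting as a competing nucleophile in step 2.

Step 2
Reactants: 2 3-(benzyloxy)-4-fluorobenzaldehyde; 3 4-bromo-2-methoxyphenol
Product: 4 3-(benzyloxy)-4-(4-bromo-2-methoxyphenoxy)benzaldehyde
Conditions: K2CO3, DMF, 120 °C
Reagents that add atoms: none
Why: Nucleophilic aromatic substitution (SNAr): the para formyl group stabilises the Meisenheimer adduct and fluoride is the best leaving group, while the unactivated aryl bromide of 3 stays as the later alkyne handle.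

Step 3
Reactants: 5 1-(2,4,6-trihydroxyphenyl)ethanone (2,4,6-trihydroxyacetophenone)
Product: 6 1-(2,6-dihydroxy-4-methoxyphenyl)ethanone
Conditions: Me2SO4 (1 equiv), K2CO3 (1 equiv), acetone, reflux
Reagents that add atoms: dimethyl sulfate, COS(=O)(=O)OC
Why: Selective O-methylation (Williamson type): the para hydroxyl is the only one not hydrogen-bonded to the acetyl group, so one equivalent of electrophile should go there.

Step 4
Reactants: 6 1-(2,6-dihydroxy-4-methoxyphenyl)ethanone
Product: 7 1-[2-(benzyloxy)-6-hydroxy-4-methoxyphenyl]ethanone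
Conditions: BnBr (1 equiv), K2CO3, acetone, reflux
Reagents that add atoms: benzyl bromide, BrCc1ccccc1
Why: Williamson mono-benzylation of two equivalent hydroxyls; after the first alkylation the remaining hydroxyl is held in a strong hydrogen bond to the carbonyl and should react far more slowly.

Step 5
Reactants: 4 3-(benzyloxy)-4-(4-bromo-2-methoxyphenoxy)benzaldehyde; 7 1-[2-(benzyloxy)-6-hydroxy-4-methoxyphenyl]ethanone
Product: 8 (E)-1-[2-(benzyloxy)-6-hydroxy-4-methoxyphenyl]-3-[3-(benzyloxy)-4-(4-bromo-2-methoxyphenoxy)phenyl]prop-2-en-1-one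
Conditions: KOH (50% aq.), EtOH/THF, rt
Reagents that add atoms: none
Why: Claisen–Schmidt condensation of a methyl ketone with a non-enolisable aldehyde; E1cB dehydration should give the E enone.

Step 6
Reactants: 8 (E)-1-[2-(benzyloxy)-6-hydroxy-4-methoxyphenyl]-3-[3-(benzyloxy)-4-(4-bromo-2-methoxyphenoxy)phenyl]prop-2-en-1-one
Product: 10 5-(benzyloxy)-2-[3-(benzyloxy)-4-(4-bromo-2-methoxyphenoxy)phenyl]-3-hydroxy-7-methoxy-4H-chromen-4-one, via racemic trans-dihydroflavonol 9 (not isolated)
Conditions: 30% H2O2, NaOH (aq.), MeOH/THF, 0 °C to rt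
Reagents that add atoms: hydrogen peroxide, OO
Why: Algar–Flynn–Oyamada oxidative cyclisation: the phenoxide closes on the β-carbon as alkaline peroxide oxygenates the α-carbon, and the resulting dihydroflavonol 9 is dehydrogenated by excess peroxide; 2'-hydroxy-4',6'-dialkoxychalcones are a known substrate class for this flavonol synthesis, the 6'-substituent being the known source of an aurone side path (see risks).

Step 7
Reactants: 10 5-(benzyloxy)-2-[3-(benzyloxy)-4-(4-bromo-2-methoxyphenoxy)phenyl]-3-hydroxy-7-methoxy-4H-chromen-4-one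
Product: 11 3,5-bis(benzyloxy)-2-[3-(benzyloxy)-4-(4-bromo-2-methoxyphenoxy)phenyl]-7-methoxy-4H-chromen-4-one
Conditions: BnBr, K2CO3, DMF, 50 °C
Reagents that add atoms: benzyl bromide, BrCc1ccccc1
Why: Williamson O-alkylation of the acidic enolic 3-hydroxyl, the only free hydroxyl in 10.

Step 8
Reactants: 11 3,5-bis(benzyloxy)-2-[3-(benzyloxy)-4-(4-bromo-2-methoxyphenoxy)phenyl]-7-methoxy-4H-chromen-4-one
Product: 13 3,5-bis(benzyloxy)-2-[3-(benzyloxy)-4-(4-ethynyl-2-methoxyphenoxy)phenyl]-7-methoxy-4H-chromen-4-one (Ar*-acetylene), via silylalkyne 12 (not isolated)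
Conditions: Me3SiC≡CH, PdCl2(PhCN)2 (cat.), [HP(t-Bu)3]BF4, CuI (cat.), i-Pr2NH, dioxane, 40 °C; then K2CO3, MeOH, rt
Reagents that add atoms: ethynyltrimethylsilane, C#C[Si](C)(C)C
Why: Sonogashira coupling; the bulky electron-rich phosphine allows oxidative addition to the electron-rich aryl bromide at mild temperature, the silyl cap prevents double coupling and is removed by base-catalysed methanolysis in the same flask.

Step 9
Reactants: 14 benzene-1,3,5-triol (phloroglucinol)
Product: 15 5-(benzyloxy)benzene-1,3-diol
Conditions: 14 (3 equiv), BnBr (1 equiv), K2CO3, DMF, rt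
Reagents that add atoms: benzyl bromide, BrCc1ccccc1
Why: Statistical Williamson mono-O-benzylation; excess triol suppresses polyalkylation, the dipolar aprotic solvent favours O- over C-alkylation, and unreacted 14 is removed with water.

Step 10
Reactants: 15 5-(benzyloxy)benzene-1,3-diol
Product: 16 5-(benzyloxy)-2-iodobenzene-1,3-diol
Conditions: I2, NaHCO3, THF/H2O, 0 °C
Reagents that add atoms: iodine, II
Why: Electrophilic aromatic iodination; under bicarbonate buffering resorcinols are iodinated at the position flanked by both hydroxyls, here also para to the benzyloxy group, and the buffer removes the acid that would otherwise cause iodine migration or loss.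

Step 11
Reactants: 16 5-(benzyloxy)-2-iodobenzene-1,3-diol; 13 3,5-bis(benzyloxy)-2-[3-(benzyloxy)-4-(4-ethynyl-2-methoxyphenoxy)phenyl]-7-methoxy-4H-chromen-4-one (Ar*-acetylene)
Product: 19 7-(benzyloxy)-5-hydroxy-2-Ar*-4H-chromen-4-one, via ynone 17 (not isolated), via enaminone 18 (not isolated)
Conditions: PdCl2(PPh3)2 (5 mol %), CO (10 atm), Et2NH/DMF, 100 °C
Reagents that add atoms: carbon monoxide, [C-]#[O+]
Why: This is the known palladium-catalysed carbonylative annulation of 2-iodophenols with terminal arylacetylenes in a secondary amine, a carbonylative Sonogashira-type coupling followed by ring closure. PdCl2(PPh3)2 is reduced in situ to zerovalent palladium, which inserts into the C–I bond of 16; CO insertion gives an aroylpalladium iodide, and amine-assisted transfer of the acetylide of 13 with reductive elimination forms C4a–C4 and C4–C3 in ynone 17. Diethylamine then adds to the ynone in conjugate fashion to give enaminone 18, and one of the two equivalent ortho hydroxyls attacks the amine-bearing carbon and expels diethylamine, forming O1–C2 and closing ring C of half 2. The closure is a 6-endo-trig oxa-Michael addition–elimination on 18, formally a 6-endo-dig cyclisation of 17; because the amine already occupies the β-carbon, the 5-exo-dig path to the aurone is shut. No stereocentre is formed. Three selectivities are needed: carbonylation must outrun direct alkynylation (copper-free conditions and CO pressure), the closure must be 6-endo (the secondary amine), and ring A must close in one sense only (the mirror plane of 16 through C2 and C5 makes both hydroxyls equivalent). The unused hydroxyl ends as the chelated 5-OH of 19, and the ether and chromone functions of 13 are spectators under these basic conditions.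

Step 12
Reactants: 19 7-(benzyloxy)-5-hydroxy-2-Ar*-4H-chromen-4-one
Product: 20 5,7-bis(benzyloxy)-2-Ar*-4H-chromen-4-one
Conditions: BnBr, K2CO3, DMF, 70 °C
Reagents that add atoms: benzyl bromide, BrCc1ccccc1
Why: Williamson benzylation of the only free hydroxyl; warming in DMF overcomes the hydrogen bond to the C4 carbonyl and removes the acidic proton before the lithiation.

Step 13
Reactants: 20 5,7-bis(benzyloxy)-2-Ar*-4H-chromen-4-one
Product: 23 5,7-bis(benzyloxy)-3-hydroxy-2-Ar*-4H-chromen-4-one, via 3-lithioflavone 21 (not isolated), via 3-boronate 22 (not isolated)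
Conditions: LiN(i-Pr)2, THF, −78 °C; B(OMe)3, −78 to 0 °C; then AcOH, 30% H2O2, 0 °C to rt
Reagents that add atoms: hydrogen peroxide, OO
Why: Known C3 lithiation of flavones followed by borate capture and oxidative 1,2-migration from boron to oxygen; only half 2 has a C3–H (alpha to the carbonyl on an oxygen-bearing double bond), half 1 has none, and benzylic ether hydrogens are not acidic enough for the amide base at −78 °C.

Step 14
Reactants: 23 5,7-bis(benzyloxy)-3-hydroxy-2-Ar*-4H-chromen-4-one
Product: 24 2-{4-[4-(3,5-dihydroxy-7-methoxy-4-oxo-4H-chromen-2-yl)-2-hydroxyphenoxy]-3-methoxyphenyl}-3,5,7-trihydroxy-4H-chromen-4-one (target)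
Conditions: H2 (1 atm), Pd(OH)2/C, THF/MeOH, rt
Reagents that add atoms: none
Why: Catalytic hydrogenolysis of five O-benzyl ethers (four aryl, one enol); methyl ethers, the diaryl ether and the pyranone double bonds are inert under these neutral conditions.

## Compound list

1 | 4-fluoro-3-hydroxybenzaldehyde | O=Cc1ccc(F)c(O)c1 | starting material
2 | 3-(benzyloxy)-4-fluorobenzaldehyde | O=Cc1ccc(F)c(OCc2ccccc2)c1 | intermediate
3 | 4-bromo-2-methoxyphenol | COc1cc(Br)ccc1O | starting material
4 | 3-(benzyloxy)-4-(4-bromo-2-methoxyphenoxy)benzaldehyde | O=Cc1ccc(Oc2ccc(Br)cc2OC)c(OCc2ccccc2)c1 | intermediate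
5 | 1-(2,4,6-trihydroxyphenyl)ethanone | CC(=O)c1c(O)cc(O)cc1O | starting material
6 | 1-(2,6-dihydroxy-4-methoxyphenyl)ethanone | CC(=O)c1c(O)cc(OC)cc1O | intermediate
7 | 1-[2-(benzyloxy)-6-hydroxy-4-methoxyphenyl]ethanone | CC(=O)c1c(O)cc(OC)cc1OCc1ccccc1 | intermediate
8 | (E)-1-[2-(benzyloxy)-6-hydroxy-4-methoxyphenyl]-3-[3-(benzyloxy)-4-(4-bromo-2-methoxyphenoxy)phenyl]prop-2-en-1-one | O=C(/C=C/c1ccc(Oc2ccc(Br)cc2OC)c(OCc2ccccc2)c1)c1c(O)cc(OC)cc1OCc1ccccc1 | intermediate
9 | trans-5-(benzyloxy)-2-[3-(benzyloxy)-4-(4-bromo-2-methoxyphenoxy)phenyl]-3-hydroxy-7-methoxychroman-4-one (racemic; 2R,3R enantiomer drawn) | O=C1c2c(OCc3ccccc3)cc(OC)cc2O[C@H](c2ccc(Oc3ccc(Br)cc3OC)c(OCc3ccccc3)c2)[C@H]1O | intermediate (not isolated)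
10 | 5-(benzyloxy)-2-[3-(benzyloxy)-4-(4-bromo-2-methoxyphenoxy)phenyl]-3-hydroxy-7-methoxy-4H-chromen-4-one | COc1cc(OCc2ccccc2)c2c(=O)c(O)c(-c3ccc(Oc4ccc(Br)cc4OC)c(OCc4ccccc4)c3)oc2c1 | intermediate
11 | 3,5-bis(benzyloxy)-2-[3-(benzyloxy)-4-(4-bromo-2-methoxyphenoxy)phenyl]-7-methoxy-4H-chromen-4-one | COc1cc(OCc2ccccc2)c2c(=O)c(OCc3ccccc3)c(-c3ccc(Oc4ccc(Br)cc4OC)c(OCc4ccccc4)c3)oc2c1 | intermediate
12 | 3,5-bis(benzyloxy)-2-{3-(benzyloxy)-4-[2-methoxy-4-(trimethylsilylethynyl)phenoxy]phenyl}-7-methoxy-4H-chromen-4-one | COc1cc(OCc2ccccc2)c2c(=O)c(OCc3ccccc3)c(-c3ccc(Oc4ccc(C#C[Si](C)(C)C)cc4OC)c(OCc4ccccc4)c3)oc2c1 | intermediate (not isolated)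
13 | 3,5-bis(benzyloxy)-2-[3-(benzyloxy)-4-(4-ethynyl-2-methoxyphenoxy)phenyl]-7-methoxy-4H-chromen-4-one | COc1cc(OCc2ccccc2)c2c(=O)c(OCc3ccccc3)c(-c3ccc(Oc4ccc(C#C)cc4OC)c(OCc4ccccc4)c3)oc2c1 | intermediate
14 | benzene-1,3,5-triol (phloroglucinol) | Oc1cc(O)cc(O)c1 | starting material
15 | 5-(benzyloxy)benzene-1,3-diol | Oc1cc(O)cc(OCc2ccccc2)c1 | intermediate
16 | 5-(benzyloxy)-2-iodobenzene-1,3-diol | Oc1cc(OCc2ccccc2)cc(O)c1I | intermediate
17 | 1-[4-(benzyloxy)-2,6-dihydroxyphenyl]-3-Ar*-prop-2-yn-1-one | O=C(C#Cc1ccc(Oc2ccc(-c3oc4cc(OC)cc(OCc5ccccc5)c4c(=O)c3OCc3ccccc3)cc2OCc2ccccc2)c(OC)c1)c1c(O)cc(OCc2ccccc2)cc1O | intermediate (not isolated)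
18 | (E)-1-[4-(benzyloxy)-2,6-dihydroxyphenyl]-3-(diethylamino)-3-Ar*-prop-2-en-1-one (geometry inconsequential) | CCN(CC)/C(=C/C(=O)c1c(O)cc(OCc2ccccc2)cc1O)c1ccc(Oc2ccc(-c3oc4cc(OC)cc(OCc5ccccc5)c4c(=O)c3OCc3ccccc3)cc2OCc2ccccc2)c(OC)c1 | intermediate (not isolated)
19 | 7-(benzyloxy)-5-hydroxy-2-Ar*-4H-chromen-4-one | O=c1cc(-c2ccc(Oc3ccc(-c4oc5cc(OC)cc(OCc6ccccc6)c5c(=O)c4OCc4ccccc4)cc3OCc3ccccc3)c(OC)c2)oc2cc(OCc3ccccc3)cc(O)c12 | intermediate
20 | 5,7-bis(benzyloxy)-2-Ar*-4H-chromen-4-one | O=c1cc(-c2ccc(Oc3ccc(-c4oc5cc(OC)cc(OCc6ccccc6)c5c(=O)c4OCc4ccccc4)cc3OCc3ccccc3)c(OC)c2)oc2cc(OCc3ccccc3)cc(OCc3ccccc3)c12 | intermediate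
21 | 5,7-bis(benzyloxy)-3-lithio-2-Ar*-4H-chromen-4-one | O=c1c([Li])c(-c2ccc(Oc3ccc(-c4oc5cc(OC)cc(OCc6ccccc6)c5c(=O)c4OCc4ccccc4)cc3OCc3ccccc3)c(OC)c2)oc2cc(OCc3ccccc3)cc(OCc3ccccc3)c12 | intermediate (not isolated)
22 | dimethyl [5,7-bis(benzyloxy)-4-oxo-2-Ar*-4H-chromen-3-yl]boronate | O=c1c(B(OC)OC)c(-c2ccc(Oc3ccc(-c4oc5cc(OC)cc(OCc6ccccc6)c5c(=O)c4OCc4ccccc4)cc3OCc3ccccc3)c(OC)c2)oc2cc(OCc3ccccc3)cc(OCc3ccccc3)c12 | intermediate (not isolated)
23 | 5,7-bis(benzyloxy)-3-hydroxy-2-Ar*-4H-chromen-4-one | O=c1c(O)c(-c2ccc(Oc3ccc(-c4oc5cc(OC)cc(OCc6ccccc6)c5c(=O)c4OCc4ccccc4)cc3OCc3ccccc3)c(OC)c2)oc2cc(OCc3ccccc3)cc(OCc3ccccc3)c12 | intermediate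
24 | 2-{4-[4-(3,5-dihydroxy-7-methoxy-4-oxo-4H-chromen-2-yl)-2-hydroxyphenoxy]-3-methoxyphenyl}-3,5,7-trihydroxy-4H-chromen-4-one | COc1cc(O)c2c(=O)c(O)c(-c3ccc(Oc4ccc(-c5oc6cc(O)cc(O)c6c(=O)c5O)cc4OC)c(O)c3)oc2c1 | target

## Step count and least certain steps

Total step count: 14. Longest linear sequence: 10 steps (steps 1, 2, 5, 6, 7, 8, 11, 12, 13, 14).

**Step 11 (key step).**
- What may go wrong: oxidative addition into the electron-rich, doubly ortho-flanked C–I bond may be slow, so that protodeiodination of 16 or alkyne homocoupling takes over. The aroylpalladium species may be captured by diethylamine instead of the acetylide. Coupling without CO insertion and 5-endo closure would lead to a benzofuran. The pyranone of half 1 may be opened by the amine at the temperature needed.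
- Fallback: a Baker–Venkataraman sequence that sets out from bromide 11 and acetophenone 5 and returns at 20. Compound 5 is dibenzylated (BnBr, K2CO3, DMF) to 1-[2,4-bis(benzyloxy)-6-hydroxyphenyl]ethanone F1. Bromide 11 is converted by palladium-catalysed hydroxycarbonylation (Pd(OAc)2, Xantphos, CO, H2O, Et3N, dioxane) into the benzoic acid Ar*-CO2H F2. Steglich esterification of F2 with F1 (EDC·HCl, DMAP, CH2Cl2) gives the 2-acetyl-3,5-bis(benzyloxy)phenyl ester F3. Acyl transfer with KOH in pyridine gives the 1,3-diketone F4, and acid-catalysed cyclodehydration (p-TsOH, toluene, 90 °C) gives 20.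

**Step 13.**
- What may go wrong: competing deprotonation at benzylic ether positions or attack of the amide on the pyranone of half 1; ring opening of the 3-lithio species before borate capture; incomplete oxidation of the boronate.
- Fallback: it sets out from 11 through the diketone F4 described under step 11 and returns at 23, placing the C3 oxygen before ring closure. F4 is α-benzoyloxylated with dibenzoyl peroxide (aqueous Na2CO3/CH2Cl2, phase-transfer conditions) to the 2-(benzoyloxy)-1,3-diketone F5. Acid-catalysed cyclodehydration gives the 3-(benzoyloxy)flavone F6, and methanolysis (K2CO3, MeOH/THF) gives 23.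

**Step 6.**
- What may go wrong: five-membered closure of the phenoxide onto the α-carbon, favoured by the 6'-benzyloxy group, which diverts material to the aurone.
- Fallback: it sets out from chalcone 8 and returns at 10. Oxidative cyclisation with catalytic I2 in DMSO at 120 °C gives the flavone 5-(benzyloxy)-2-[3-(benzyloxy)-4-(4-bromo-2-methoxyphenoxy)phenyl]-7-methoxy-4H-chromen-4-one F7. Dimethyldioxirane in acetone/CH2Cl2 at 0 °C gives the racemic 2,3-epoxide F8, and p-TsOH opens it to 10.

**Step 10.**
- What may go wrong: iodination at C4 or C6 (between a hydroxyl and the benzyloxy group), double iodination, or acid-induced migration and loss of iodine during work-up.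
- Fallback: directed metalation, which sets out from 15 and returns at 16. Compound 15 is converted with MOMCl and i-Pr2NEt into 1-(benzyloxy)-3,5-bis(methoxymethoxy)benzene F9. n-BuLi in THF at 0 °C lithiates between the two acetal oxygens to give the aryllithium F10, iodine gives 5-(benzyloxy)-2-iodo-1,3-bis(methoxymethoxy)benzene F11, and HCl in MeOH releases 16.

**Step 14.**
- What may go wrong: stalling at partly debenzylated, poorly soluble intermediates, or slow over-reduction of a pyranone double bond on prolonged exposure.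
- Fallback: it sets out from 23 and returns at 24 with no new compound. The benzyl ethers are cleaved with BCl3 and pentamethylbenzene as cation scavenger in CH2Cl2 at −78 °C, conditions under which unchelated aryl methyl ethers are retained.

## Further compounds

F1 | step 11 | 1-[2,4-bis(benzyloxy)-6-hydroxyphenyl]ethanone | CC(=O)c1c(O)cc(OCc2ccccc2)cc1OCc1ccccc1
F2 | step 11 | 4-[2-(benzyloxy)-4-(3,5-bis(benzyloxy)-7-methoxy-4-oxo-4H-chromen-2-yl)phenoxy]-3-methoxybenzoic acid (Ar*-CO2H) | COc1cc(OCc2ccccc2)c2c(=O)c(OCc3ccccc3)c(-c3ccc(Oc4ccc(C(=O)O)cc4OC)c(OCc4ccccc4)c3)oc2c1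
F3 | step 11 | 2-acetyl-3,5-bis(benzyloxy)phenyl 4-[2-(benzyloxy)-4-(3,5-bis(benzyloxy)-7-methoxy-4-oxo-4H-chromen-2-yl)phenoxy]-3-methoxybenzoate | COc1cc(OCc2ccccc2)c2c(=O)c(OCc3ccccc3)c(-c3ccc(Oc4ccc(C(=O)Oc5cc(OCc6ccccc6)cc(OCc6ccccc6)c5C(C)=O)cc4OC)c(OCc4ccccc4)c3)oc2c1
F4 | step 11 | 1-[2,4-bis(benzyloxy)-6-hydroxyphenyl]-3-Ar*-propane-1,3-dione | COc1cc(OCc2ccccc2)c2c(=O)c(OCc3ccccc3)c(-c3ccc(Oc4ccc(C(=O)CC(=O)c5c(O)cc(OCc6ccccc6)cc5OCc5ccccc5)cc4OC)c(OCc4ccccc4)c3)oc2c1
F5 | step 13 | 2-(benzoyloxy)-1-[2,4-bis(benzyloxy)-6-hydroxyphenyl]-3-Ar*-propane-1,3-dione (racemic, enolisable) | COc1cc(OCc2ccccc2)c2c(=O)c(OCc3ccccc3)c(-c3ccc(Oc4ccc(C(=O)C(OC(=O)c5ccccc5)C(=O)c5c(O)cc(OCc6ccccc6)cc5OCc5ccccc5)cc4OC)c(OCc4ccccc4)c3)oc2c1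
F6 | step 13 | 3-(benzoyloxy)-5,7-bis(benzyloxy)-2-Ar*-4H-chromen-4-one | O=c1c(OC(=O)c2ccccc2)c(-c2ccc(Oc3ccc(-c4oc5cc(OC)cc(OCc6ccccc6)c5c(=O)c4OCc4ccccc4)cc3OCc3ccccc3)c(OC)c2)oc2cc(OCc3ccccc3)cc(OCc3ccccc3)c12
F7 | step 6 | 5-(benzyloxy)-2-[3-(benzyloxy)-4-(4-bromo-2-methoxyphenoxy)phenyl]-7-methoxy-4H-chromen-4-one | COc1cc(OCc2ccccc2)c2c(=O)cc(-c3ccc(Oc4ccc(Br)cc4OC)c(OCc4ccccc4)c3)oc2c1
F8 | step 6 | 2,3-epoxide of F7 (racemic, cis-fused; one enantiomer drawn) | O=C1c2c(OCc3ccccc3)cc(OC)cc2O[C@@]2(c3ccc(Oc4ccc(Br)cc4OC)c(OCc4ccccc4)c3)O[C@@H]12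
F9 | step 10 | 1-(benzyloxy)-3,5-bis(methoxymethoxy)benzene | COCOc1cc(OCOC)cc(OCc2ccccc2)c1
F10 | step 10 | [4-(benzyloxy)-2,6-bis(methoxymethoxy)phenyl]lithium | [Li]c1c(OCOC)cc(OCc2ccccc2)cc1OCOC
F11 | step 10 | 5-(benzyloxy)-2-iodo-1,3-bis(methoxymethoxy)benzene | COCOc1cc(OCc2ccccc2)cc(OCOC)c1I
F0 | step 14 | none | none
A1 | alternative 1 | methyl 3-methoxy-2-oxo-2H-pyran-5-carboxylate | COC(=O)C1=COC(=O)C(OC)=C1
A2 | alternative 1 | 2-[3-(benzyloxy)-4-(ethynyloxy)phenyl]-1,3-dioxolane | C#COc1ccc(C2OCCO2)cc1OCc1ccccc1
A3 | alternative 1 | methyl 4-[2-(benzyloxy)-4-(1,3-dioxolan-2-yl)phenoxy]-3-methoxybenzoate | COC(=O)c1ccc(Oc2ccc(C3OCCO3)cc2OCc2ccccc2)c(OC)c1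
A4 | alternative 2 | methyl (E)-9-{4-[2-(benzyloxy)-4-(1,3-dioxolan-2-yl)phenoxy]-3-methoxyphenyl}-3,5,7-trioxonon-8-enoate | COC(=O)CC(=O)CC(=O)CC(=O)/C=C/c1ccc(Oc2ccc(C3OCCO3)cc2OCc2ccccc2)c(OC)c1
A5 | alternative 2 | (E)-3-{4-[2-(benzyloxy)-4-(1,3-dioxolan-2-yl)phenoxy]-3-methoxyphenyl}-1-(2,4,6-trihydroxyphenyl)prop-2-en-1-one | O=C(/C=C/c1ccc(Oc2ccc(C3OCCO3)cc2OCc2ccccc2)c(OC)c1)c1c(O)cc(O)cc1O
A6 | alternative 3 | 2,4-dimethoxy-6-(trimethylsilyl)phenyl trifluoromethanesulfonate | COc1cc(OC)c(OS(=O)(=O)C(F)(F)F)c([Si](C)(C)C)c1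
A7 | alternative 3 | methyl 2-(benzyloxy)-3-{3-(benzyloxy)-4-[4-(1,3-dioxolan-2-yl)-2-methoxyphenoxy]phenyl}-3-oxopropanoate (racemic) | COC(=O)C(OCc1ccccc1)C(=O)c1ccc(Oc2ccc(C3OCCO3)cc2OC)c(OCc2ccccc2)c1
A8 | alternative 3 | 3-(benzyloxy)-2-{3-(benzyloxy)-4-[4-(1,3-dioxolan-2-yl)-2-methoxyphenoxy]phenyl}-5,7-dimethoxy-4H-chromen-4-one | COc1cc(OC)c2c(=O)c(OCc3ccccc3)c(-c3ccc(Oc4ccc(C5OCCO5)cc4OC)c(OCc4ccccc4)c3)oc2c1
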